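Readings and results come from a simulation for an exercise, noise included.

We decide to count what is left, not what is made: a fraction left keeps a catalyst's preference in view, and a product amount hides it.

in all of them: free catalyst 50 µM (in portions, 2)
- eta: left-handed substrate 0.025 M; right-handed substrate 0.025 M; reagent 0.075 M; temperature −6 °C; run made earlier; portions every 2.0 min
- gamma: left-handed substrate 0.038 M; right-handed substrate 0.038 M; reagent 0.075 M; temperature 35 °C; run made earlier; portions every 2.0 min
- theta: left-handed substrate 0.050 M; right-handed substrate 0.050 M; reagent 0.037 M; temperature −6 °C; run made earlier; portions every 2.0 min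
- cedar: left-handed substrate 0.050 M; right-handed substrate 0.050 M; reagent 0.0750 M; temperature 50 °C; the portions of free catalyst follow each other after 2.0 min, the first at the start; time 1.5 h
- maple: left-handed substrate 0.050 M; right-handed substrate 0.050 M; reagent 0.0750 M; temperature −25 °C; the portions of free catalyst follow each other after 2.0 min, the first at the start; time 1.5 h
- oak: left-handed substrate 0.050 M; right-handed substrate 0.050 M; reagent 0.0750 M; temperature 25 °C; the portions of free catalyst follow each other after 2.0 min, the first at the start; time 1.5 h
- elm: left-handed substrate 0.050 M; right-handed substrate 0.050 M; reagent 0.0750 M; temperature 0 °C; the portions of free catalyst follow each other after 2.0 min, the first at the start; time 1.5 h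

- eta (time / h: left-handed product / %, right-handed product / %, left-handed substrate / %): 2.00: 47.2, 2.7, 3.0; 4.00: 50.4, 6.0, 0; 6.00: 50.0, 8.1, 0.2; 10.0: 50.0, 12.8, 0.3; 15.0: 49.6, 15.6, 0.2; 30.0: 50.0, 20.6, 0
- gamma (time / h: left-handed product / %, right-handed product / %, left-handed substrate / %): 0.667: 15.8, 3.5, 33.6; 1.33: 18.0, 4.1, 32.4; 2.00: 18.7, 4.1, 31.4; 3.00: 19.1, 4.1, 31.5; 4.00: 18.7, 4.0, 31.6
- theta (time / h: left-handed product / %, right-handed product / %, left-handed substrate / %): 2.00: 16.6, 0.2, 34.4; 4.00: 23.2, 0.4, 26.4; 8.00: 28.0, 0.6, 22.1; 15.0: 29.2, 1.1, 20.8; 30.0: 29.6, 0.6, 20.4

(standard deviation of a reading: 0.3 percentage points)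

- free catalyst is single-handed; left-handed substrate and right-handed substrate are mirror images of each other, charged as a racemate, each of them at the stated concentration
- the numbers in the tables scatter by 0.3 percentage points (one standard deviation)
- an excess is the difference of the two amounts in percent of their sum
- an excess is below zero if the other one leads

- which flask leads in excess of left-handed product over right-handed product ("all alike" within 1.5 percentage points) (cedar / maple / oak / elm / all alike)
- excess of left-handed product over right-handed product at the end, cedar
- excess of left-handed product over right-handed product at the end, maple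
- excess of left-handed product over right-handed product at the end, oak
- excess of left-handed product over right-handed product at the end, elm

1. The puzzle: the eta run, one flask at −6 °C, shows an excess of left-handed product of 89.2% at 2.00 h but 41.6% at 30.0 h. The catalyst and temperature are the same, so has the preference gone?

2. Each hand is half of the percent scale, so we double the readings. At 2.00 h in eta, the left-handed fraction left is 0.0600, and the right-handed fraction, taken from its product, is 0.946.

3. The selectivity factor s is the logarithm of the left-handed fraction left over the logarithm of the right-handed fraction left. For eta it reads 50.7.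

4. We test it on theta, also at −6 °C, but with twice the substrate charge and half the reagent. With the left-handed reading at 15.0 h, this s predicts 0.858% right-handed product, and the reading is 1.1%, within scatter.

5. This clears the puzzle. At 4.00 h, eta reads 0% left-handed substrate and 50.4% left-handed product, about its whole charge; by 30.0 h left-handed product reads 50.0%, while right-handed product has gone from 6.0% to 20.6%. So the excess in eta falls as its conversion rises, and s need not move.

6. While both fractions stay near one, the excess at a fixed s is close to (s − 1)/(s + 1), its ceiling. That gives 96.1% at −6 °C. The gamma run reads s = 5.50, so its ceiling is 69.2% at 35 °C. Taking s to go on falling as the temperature rises, through and beyond these two readings, we place maple above the first, elm just below it, oak just above the second and cedar below it, assuming maple keeps most of its left-handed substrate.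

7. The forecast says maple leads, with cedar 42%, maple 98%, oak 75% and elm 94%: “Only selectivity s matters, with conversion a minor correction”.

8. Maple leads at 99.1%, ahead of elm at 93.1%, oak at 75.7% and cedar at 42.6%.

    free catalyst + left-handed substrate ⇌ catalyst intermediate A (K = 57.0 L mol⁻¹, k = 10000 L mol⁻¹ s⁻¹, Ea = 17.0 kJ mol⁻¹, ΔH = −39.0 kJ mol⁻¹)
    free catalyst + right-handed substrate ⇌ catalyst intermediate B (K = 14.0 L mol⁻¹, k = 180 L mol⁻¹ s⁻¹, Ea = 42.0 kJ mol⁻¹, ΔH = −4.00 kJ mol⁻¹)
    reagent + catalyst intermediate A → free catalyst + left-handed product (k = 12.0 L mol⁻¹ s⁻¹, Ea = 37.0 kJ mol⁻¹)
    reagent + catalyst intermediate B → free catalyst + right-handed product (k = 5.40 L mol⁻¹ s⁻¹, Ea = 42.0 kJ mol⁻¹)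
    2 reagent → homo dimer (k = 0.0130 L mol⁻¹ s⁻¹, Ea = 66.0 kJ mol⁻¹)
    (constants at 25 °C)

At 1.50 h, maple still holds 79% of its left-handed charge. Its s, from that fraction and 0.0492% right-handed product, is 239, larger than the 50.7 read from eta, and its ceiling is 99.2%. Elm at 1.50 h gives s = 40.3. Carried to the left-handed substrate elm shows at 15.0 h, this s gives 2.64% right-handed product, and elm stands at 2.67%. At 15.0 h, maple has 0.741% left-handed substrate and its excess is 96.5%.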